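The plan rests on cutting the lactone C3–C4 bond by a [3,3] shift. Because lactone C4 bears both the ring C5H2–O1 unit and the aroyl carbon C7', the chain O1–C5–C4–C7' is a (Z)-2-aryl-but-2-ene-1,4-diol in disguise; an extra methyl carbinol on C7' stores chirality and later leaves as acetaldehyde, uncovering the ketone. Heating that diol with an orthoester of the 3-arylpropanoic acid gives a seven-membered 1,3-dioxepine ketene acetal, which contracts in one operation to the butyrolactone: the C3–C4 bond, the lactone ring, the C4 stereocentre and the masked C7' ketone arise together. The precursor is a lactate-derived (R,Z)-3-aryl-pent-2-ene-1,4-diol condensed as a cyclic orthoester.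

Key step: step 10

Remark: lignan-type numbering is used (O1, C2 carbonyl, C3 benzyl-bearing, C4 aroyl-bearing, C5 ring CH2, C7' ketone carbon); C4 is correctly named 4S while it carries the propenyl group and 4R once the ketone is present, with no change in its spatial arrangement.

Step 1
Reactants: 1 methyl (R)-lactate; 2 acetyl chloride
Product: 3 methyl (R)-2-acetoxypropanoate
Conditions: pyridine (1.5 equiv), CH2Cl2, 0 °C to rt
Reagents that add atoms: none
Why: Pyridine-mediated O-acylation of the secondary alcohol by the acid chloride (nucleophilic acyl substitution) is fast and does not touch the stereocentre.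

Step 2
Reactants: 3 methyl (R)-2-acetoxypropanoate
Product: 4 (R)-4-hydroxy-5-methylfuran-2(5H)-one ((R)-5-methyltetronic acid)
Conditions: LiN(SiMe3)2 (2.5 equiv), THF, −78 °C; then cold 2 M HCl
Reagents that add atoms: none
Why: Dieckmann-type (intramolecular Claisen) condensation in which the acetate enolate, formed kinetically at −78 °C, attacks the neighbouring methyl ester and the product is held as its lithium tetronate by the excess base, so the (R) centre at C5 should not be deprotonated.

Step 3
Reactants: 4 (R)-5-methyltetronic acid
Product: 5 (R)-2-methyl-5-oxo-2,5-dihydrofuran-3-yl trifluoromethanesulfonate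
Conditions: Tf2O (1.1 equiv), i-Pr2NEt (1.2 equiv), CH2Cl2, −78 °C; used promptly
Reagents that add atoms: trifluoromethanesulfonic anhydride, O=S(=O)(OS(=O)(=O)C(F)(F)F)C(F)(F)F
Why: O-sulfonylation of the vinylogous acid with a hindered amine at low temperature should give the vinylogous acyl triflate without enolising the C5–H.

Step 4
Reactants: 5 (R)-5-methyltetronic acid enol triflate; 6 4-benzyloxy-3-methoxyphenylboronic acid
Product: 7 (R)-4-(4-benzyloxy-3-methoxyphenyl)-5-methylfuran-2(5H)-one
Conditions: PdCl2(PPh3)2 (3 mol%), KF (3 equiv), THF–H2O (10:1), 40 °C; enantiopurity checked by chiral HPLC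
Reagents that add atoms: none
Why: Suzuki–Miyaura coupling in which the electron-poor vinyl triflate adds oxidatively with ease and fluoride activates the boronic acid without being basic enough to enolise the C5–H, so the (R) centre should survive.

Step 5
Reactants: 7 (R)-4-(4-benzyloxy-3-methoxyphenyl)-5-methylfuran-2(5H)-one
Product: 9 (2Z,4R)-3-(4-benzyloxy-3-methoxyphenyl)pent-2-ene-1,4-diol, via lactol 8 (not isolated)
Conditions: i-Bu2AlH (4 equiv), CH2Cl2, −78 to 0 °C; aq. potassium sodium tartrate
Reagents that add atoms: none
Why: Hydride 1,2-reduction of the lactone by i-Bu2AlH passes through the lactol aluminate, which opens and is reduced again, so the ring geometry is carried over as the Z alkene and the untouched carbinol keeps its (R) configuration, while the tartrate work-up avoids acid that would cyclodehydrate the diol.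

Step 6
Reactants: 10 3-(4-hydroxy-3-methoxyphenyl)propanoic acid (dihydroferulic acid)
Product: 11 3-(4-benzyloxy-3-methoxyphenyl)propanoic acid
Conditions: BnBr (1.3 equiv), KOH (3 equiv), EtOH–H2O, reflux; then HCl to pH 2
Reagents that add atoms: benzyl bromide, BrCc1ccccc1
Why: Williamson ether synthesis on the phenoxide, where any benzyl ester formed in aqueous ethanolic hydroxide is saponified again, so only the phenol should end up benzylated.

Step 7
Reactants: 11 3-(4-benzyloxy-3-methoxyphenyl)propanoic acid
Product: 13 3-(4-benzyloxy-3-methoxyphenyl)propanamide, via acyl imidazole 12 (not isolated)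
Conditions: 1,1'-carbonyldiimidazole (1.2 equiv), THF, rt; then aq. NH3, 0 °C to rt
Reagents that add atoms: ammonia, N
Why: Activation of the acid as its acyl imidazolide and aminolysis by ammonia (nucleophilic acyl substitution) should give the primary amide under conditions inert to the aryl ethers.

Step 8
Reactants: 13 3-(4-benzyloxy-3-methoxyphenyl)propanamide
Product: 14 3-(4-benzyloxy-3-methoxyphenyl)propanenitrile
Conditions: (CF3CO)2O (1.2 equiv), pyridine (2.5 equiv), CH2Cl2, 0 °C
Reagents that add atoms: none
Why: Dehydration of a primary amide, in which O-trifluoroacetylation and pyridine-induced loss of trifluoroacetate should deliver the nitrile at 0 °C.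

Step 9
Reactants: 14 3-(4-benzyloxy-3-methoxyphenyl)propanenitrile
Product: 16 trimethyl 3-(4-benzyloxy-3-methoxyphenyl)orthopropanoate, via imidate hydrochloride 15 (not isolated)
Conditions: HCl (g), MeOH (1.1 equiv), Et2O, 0 °C; evaporate; then MeOH (excess), hexane, rt; filtration through basic Al2O3
Reagents that add atoms: methanol, CO
Why: Pinner reaction, in which dry HCl and one equivalent of methanol convert the nitrile into the imidate hydrochloride and alcoholysis of that salt by excess methanol gives the orthoester as ammonium chloride precipitates, the product then being kept away from acid and moisture.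

Step 10
Reactants: 9 (2Z,4R)-3-(4-benzyloxy-3-methoxyphenyl)pent-2-ene-1,4-diol; 16 trimethyl 3-(4-benzyloxy-3-methoxyphenyl)orthopropanoate (1.1 equiv)
Product: 20 (3R,4S)-3-(4-benzyloxy-3-methoxybenzyl)-4-[(Z)-1-(4-benzyloxy-3-methoxyphenyl)prop-1-en-1-yl]dihydrofuran-2(3H)-one, via cyclic orthoester 17 (not isolated), via ketene acetal 18 (not isolated), via C3-epimeric lactone 19 (not isolated)
Conditions: t-BuCO2H (5 mol%), xylene, 100 °C (MeOH distilled off), then 145 °C; then DBU (1 equiv), 110 °C, same flask
Reagents that add atoms: none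
Why: Weak-acid orthoester exchange ties both hydroxyls of 9 to the orthoester carbon of 16 to give the dioxepine 17 (the second C–O bond closes the seven-membered ring by 7-exo-trig attack on a dialkoxycarbenium ion), loss of one more methanol near 145 °C gives ketene acetal 18, and its O–C=C unit plus the ring allyl ether then undergo a concerted, suprafacial [3,3] shift in which the exocyclic carbon bonds to the ring =CH carbon as the secondary allylic C–O bond breaks. The closest known reaction type is the Johnson orthoester Claisen of (Z)-but-2-ene-1,4-diols to β-vinyl-γ-butyrolactones, allied with Claisen ring contractions of cyclic ketene acetals and with 1,3-chirality transfer from secondary allylic alcohols. The butyrolactone ring (O1–C2–C3–C4–C5) is closed by the new C3–C4 σ bond in a pericyclic 7-to-5 contraction through a chair-like bicyclo[3.2.1] transition state, not by a polar cyclisation, so ring-closure rules for nucleophilic attack are not at issue; should 17 open and the acyclic mixed ketene acetal on the secondary oxygen rearrange instead, the same alkene face is used and the primary hydroxyl lactonises onto the ester to the same product. C4 is controlled by the (R)-carbinol: allylic 1,3-strain with the cis CH2O group keeps the carbinol H inside and the methyl outside, so the new bond is made on the face that carried the breaking C–O bond, which gives 4S (the arrangement that becomes 4R in the target) together with the (Z)-propenyl group. C3 is not controlled in the shift and is set in the same flask by DBU, which equilibrates this single acidic centre to the trans lactone against the non-acidic C4; chromatography then removes residual cis epimer and any (E)-propenyl isomer, the latter being the carrier of the wrong C4 configuration. The selectivity needed is cleavage of the secondary rather than the primary allylic C–O bond, favoured because that course avoids a quaternary centre, leaves the new alkene conjugated with the arene and is accelerated by the methyl group on the departing carbon, while the weak acid and non-polar solvent keep the electron-rich allyl system from ionising.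

Step 11
Reactants: 20 (3R,4S)-3-(4-benzyloxy-3-methoxybenzyl)-4-[(Z)-1-(4-benzyloxy-3-methoxyphenyl)prop-1-en-1-yl]dihydrofuran-2(3H)-one
Product: 22 (3R,4R)-3-(4-benzyloxy-3-methoxybenzyl)-4-(4-benzyloxy-3-methoxybenzoyl)dihydrofuran-2(3H)-one, via ozonide 21 (not isolated)
Conditions: O3, CH2Cl2, −78 °C, Sudan Red 7B end-point; then PPh3 (1.5 equiv), −78 °C to rt
Reagents that add atoms: ozone, [O-][O+]=O
Why: Ozonolysis, in which 1,3-dipolar cycloaddition of ozone to the electron-rich trisubstituted alkene (faster than attack on the dialkoxyarenes, hence the dye end-point) gives the ozonide and neutral reduction by PPh3 should release the C7' aryl ketone and acetaldehyde without any base that could epimerise the now acidic C4–H, both stereocentres keeping their spatial arrangement and C4 being named R only because the carbonyl carbon now outranks C5.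

Step 12
Reactants: 22 (3R,4R)-3-(4-benzyloxy-3-methoxybenzyl)-4-(4-benzyloxy-3-methoxybenzoyl)dihydrofuran-2(3H)-one
Product: 23 (3R,4R)-3-(4-hydroxy-3-methoxybenzyl)-4-(4-hydroxy-3-methoxybenzoyl)dihydrofuran-2(3H)-one (CNP0159909.1)
Conditions: H2 (1 atm, stopped at 2 equiv uptake), Pd/C (10%), EtOAc, rt
Reagents that add atoms: none
Why: Catalytic hydrogenolysis of the two aryl benzyl ethers over Pd/C is much faster in neutral ethyl acetate than reduction of the electron-rich 4-oxygenated aryl ketone, so stopping at two equivalents of hydrogen should give the diphenol with both stereocentres untouched.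

Compound list
1 | methyl (R)-lactate (methyl (2R)-2-hydroxypropanoate) | C[C@@H](O)C(=O)OC | starting material
2 | acetyl chloride | CC(=O)Cl | starting material
3 | methyl (R)-2-acetoxypropanoate | C[C@@H](OC(C)=O)C(=O)OC | intermediate
4 | (R)-4-hydroxy-5-methylfuran-2(5H)-one ((R)-5-methyltetronic acid) | C[C@H]1OC(=O)C=C1O | intermediate
5 | (R)-2-methyl-5-oxo-2,5-dihydrofuran-3-yl trifluoromethanesulfonate | C[C@H]1OC(=O)C=C1OS(=O)(=O)C(F)(F)F | intermediate
6 | 4-benzyloxy-3-methoxyphenylboronic acid | OB(O)c1ccc(OCc2ccccc2)c(OC)c1 | starting material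
7 | (R)-4-(4-benzyloxy-3-methoxyphenyl)-5-methylfuran-2(5H)-one | C[C@H]1OC(=O)C=C1c1ccc(OCc2ccccc2)c(OC)c1 | intermediate
8 | (5R)-4-(4-benzyloxy-3-methoxyphenyl)-5-methyl-2,5-dihydrofuran-2-ol (lactol, present as its aluminium alkoxide, both configurations at C2) | C[C@H]1OC(O)C=C1c1ccc(OCc2ccccc2)c(OC)c1 | intermediate
9 | (2Z,4R)-3-(4-benzyloxy-3-methoxyphenyl)pent-2-ene-1,4-diol | C[C@@H](O)/C(=C\CO)c1ccc(OCc2ccccc2)c(OC)c1 | intermediate
10 | 3-(4-hydroxy-3-methoxyphenyl)propanoic acid (dihydroferulic acid) | COc1cc(CCC(=O)O)ccc1O | starting material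
11 | 3-(4-benzyloxy-3-methoxyphenyl)propanoic acid | COc1cc(CCC(=O)O)ccc1OCc1ccccc1 | intermediate
12 | 1-[3-(4-benzyloxy-3-methoxyphenyl)propanoyl]imidazole | COc1cc(CCC(=O)n2ccnc2)ccc1OCc1ccccc1 | intermediate
13 | 3-(4-benzyloxy-3-methoxyphenyl)propanamide | COc1cc(CCC(N)=O)ccc1OCc1ccccc1 | intermediate
14 | 3-(4-benzyloxy-3-methoxyphenyl)propanenitrile | N#CCCc1ccc(OCc2ccccc2)c(OC)c1 | intermediate
15 | methyl 3-(4-benzyloxy-3-methoxyphenyl)propanimidate hydrochloride | Cl.COC(=N)CCc1ccc(OCc2ccccc2)c(OC)c1 | intermediate
16 | trimethyl 3-(4-benzyloxy-3-methoxyphenyl)orthopropanoate (1-benzyloxy-2-methoxy-4-(3,3,3-trimethoxypropyl)benzene) | COC(CCc1ccc(OCc2ccccc2)c(OC)c1)(OC)OC | intermediate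
17 | (4R)-5-(4-benzyloxy-3-methoxyphenyl)-2-[2-(4-benzyloxy-3-methoxyphenyl)ethyl]-2-methoxy-4-methyl-4,7-dihydro-1,3-dioxepine (both configurations at C2) | C[C@H]1OC(OC)(CCc2ccc(OCc3ccccc3)c(OC)c2)OCC=C1c1ccc(OCc2ccccc2)c(OC)c1 | intermediate
18 | (4R)-5-(4-benzyloxy-3-methoxyphenyl)-2-[2-(4-benzyloxy-3-methoxyphenyl)ethylidene]-4-methyl-4,7-dihydro-1,3-dioxepine (exocyclic geometry not defined) | C[C@H]1OC(=CCc2ccc(OCc3ccccc3)c(OC)c2)OCC=C1c1ccc(OCc2ccccc2)c(OC)c1 | intermediate
19 | (4S)-3-(4-benzyloxy-3-methoxybenzyl)-4-[(Z)-1-(4-benzyloxy-3-methoxyphenyl)prop-1-en-1-yl]dihydrofuran-2(3H)-one, mixture of C3 epimers | COc1cc(CC2C(=O)OC[C@@H]2/C(=C/C)c2ccc(OCc3ccccc3)c(OC)c2)ccc1OCc1ccccc1 | intermediate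
20 | (3R,4S)-3-(4-benzyloxy-3-methoxybenzyl)-4-[(Z)-1-(4-benzyloxy-3-methoxyphenyl)prop-1-en-1-yl]dihydrofuran-2(3H)-one (trans) | COc1cc(C[C@H]2C(=O)OC[C@@H]2/C(=C/C)c2ccc(OCc3ccccc3)c(OC)c2)ccc1OCc1ccccc1 | intermediate
21 | secondary ozonide of 20: the lactone C4 carries a 3-(4-benzyloxy-3-methoxyphenyl)-5-methyl-1,2,4-trioxolan-3-yl group (trioxolane centres as formed) | COc1cc(C[C@H]2C(=O)OC[C@@H]2C3(c4ccc(OCc5ccccc5)c(OC)c4)OOC(C)O3)ccc1OCc1ccccc1 | intermediate
22 | (3R,4R)-3-(4-benzyloxy-3-methoxybenzyl)-4-(4-benzyloxy-3-methoxybenzoyl)dihydrofuran-2(3H)-one | COc1cc(C[C@H]2C(=O)OC[C@@H]2C(=O)c2ccc(OCc3ccccc3)c(OC)c2)ccc1OCc1ccccc1 | intermediate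
23 | (3R,4R)-3-(4-hydroxy-3-methoxybenzyl)-4-(4-hydroxy-3-methoxybenzoyl)dihydrofuran-2(3H)-one (CNP0159909.1) | COc1cc(C[C@H]2C(=O)OC[C@@H]2C(=O)c2ccc(O)c(OC)c2)ccc1O | target

Total step count: 12
Longest linear sequence: 8 steps (steps 1 to 5, then 10, 11 and 12); the orthoester branch (steps 6 to 9) joins at step 10.

Steps most likely to fail

Step 10. The shift may take the wrong regiochemical course (cleavage of the primary allylic C–O bond with bonding to the aryl-bearing carbon), or the acid may ionise the electron-rich allylic system, which would erode the chirality transfer or cyclodehydrate the diol. The fallback sets out from 9 and removes the regiochemical choice. Selective silylation of the primary allylic hydroxyl (t-BuMe2SiCl, imidazole, CH2Cl2, −20 °C) should give (2R,3Z)-3-(4-benzyloxy-3-methoxyphenyl)-5-(tert-butyldimethylsilyloxy)pent-3-en-2-ol F1. An ordinary acyclic Johnson orthoester Claisen of its secondary hydroxyl with 16 (EtCO2H cat., xylene, 140 °C) should then give methyl (3S,4Z)-2-(4-benzyloxy-3-methoxybenzyl)-4-(4-benzyloxy-3-methoxyphenyl)-3-[(tert-butyldimethylsilyloxy)methyl]hex-4-enoate F2 through the same strain-controlled alkene face. Bu4NF in THF removes the silyl group and the freed primary alkoxide closes onto the methyl ester, which returns to the route at 19; DBU equilibration as in step 10 then gives 20.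

Step 4. Base-mediated enolisation of the C5–H (through the aromatic 2-oxidofuran) may erode the enantiopurity during the coupling, or the triflate may hydrolyse faster than it couples. The fallback sets out from 5 and makes the coupling base-free: a Stille coupling with tributyl(4-benzyloxy-3-methoxyphenyl)stannane F3 under Pd2(dba)3, AsPh3 and LiCl in N-methylpyrrolidone at room temperature. The stannane would be prepared from purchased 1-benzyloxy-4-bromo-2-methoxybenzene by bromine–lithium exchange with n-BuLi at −78 °C and quench with Bu3SnCl. The fallback returns to the route at 7.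

Step 11. Ozone may attack the two dialkoxyarenes or the benzylic ether C–H bonds before the hindered trisubstituted alkene is consumed. The fallback sets out from 20 and separates oxidation from cleavage: dihydroxylation with catalytic OsO4 and N-methylmorpholine N-oxide in acetone–water should give the vicinal diol (3R,4R)-3-(4-benzyloxy-3-methoxybenzyl)-4-[1-(4-benzyloxy-3-methoxyphenyl)-1,2-dihydroxypropyl]dihydrofuran-2(3H)-one F4. Glycol cleavage with NaIO4 in pH 7 buffered aqueous THF then returns to the route at 22.

Further compounds
F1 | step 10 | (2R,3Z)-3-(4-benzyloxy-3-methoxyphenyl)-5-(tert-butyldimethylsilyloxy)pent-3-en-2-ol | C[C@@H](O)/C(=C\CO[Si](C)(C)C(C)(C)C)c1ccc(OCc2ccccc2)c(OC)c1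
F2 | step 10 | methyl (3S,4Z)-2-(4-benzyloxy-3-methoxybenzyl)-4-(4-benzyloxy-3-methoxyphenyl)-3-[(tert-butyldimethylsilyloxy)methyl]hex-4-enoate (C2 epimers) | COC(=O)C(Cc1ccc(OCc2ccccc2)c(OC)c1)[C@H](CO[Si](C)(C)C(C)(C)C)/C(=C/C)c1ccc(OCc2ccccc2)c(OC)c1
F3 | step 4 | tributyl(4-benzyloxy-3-methoxyphenyl)stannane | CCCC[Sn](CCCC)(CCCC)c1ccc(OCc2ccccc2)c(OC)c1
F4 | step 11 | (3R,4R)-3-(4-benzyloxy-3-methoxybenzyl)-4-[1-(4-benzyloxy-3-methoxyphenyl)-1,2-dihydroxypropyl]dihydrofuran-2(3H)-one (diol centres as formed) | COc1cc(C[C@H]2C(=O)OC[C@@H]2C(O)(C(C)O)c2ccc(OCc3ccccc3)c(OC)c2)ccc1OCc1ccccc1
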